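The flask is read at 0.80 s, 12 s and 3.0 min, and each reading is J divided by L, both as fractions of the Q charged. The violet run is this same flask, followed so far.

| flask | Q | G | remark | time |
|---|---|---|---|---|
| violet | 0.84 M | 21 mM | the very flask that is asked about, followed so far |  |
| amber | 1.7 M | 21 mM | run made earlier |  |
| flask | 0.84 M | 21 mM |  | 3.0 min |

- violet (time / s: J / %, L / %): 10.0: 16.7, 0.9; 15.0: 19.4, 0.1; 20.0: 22.9, 0.8; 25.0: 23.8, 1.8; 30.0: 24.4, 0.6
- amber (time / s: J / %, L / %): 10.0: 16.7, 1.4; 25.0: 24.3, 1.6; 40.0: 25.7, 0.6; 60.0: 26.2, 1.4; 90.0: 26.4, 2.6; 120: 26.0, 2.7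

(standard deviation of a reading: 0.5 percentage points)

- the analysis behind the earlier runs scatters by 0.5 percentage points, standard deviation

- ratio of J to L at 0.80 s
- ratio of J to L at 12 s
- ratio of J to L at 3.0 min

1. Amber J stops climbing: its readings at 60.0 s, 90.0 s and 120 s average 26.2%, read as the plateau.

2. Take the fraction left, 1 − J/plateau, in place of the fraction made. Amber, with 1.7 M of Q against 0.84 M, reads 16.7% of J at 10.0 s and violet reads 16.7%, so the two runs can be pooled. Their mean at 25.0 s leaves 0.0821.

3. A first-order approach halves its fraction left in equal times. That gives 6.93 s, the relaxation half-life of the climb, the time in which the fraction left halves. The reading at 10.0 s leaves 0.363, and this half-life gives 0.368.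

4. So the numerator follows: J is 2.01% at 0.80 s and 18.3% at 12 s. The time 3.0 min spans 26.0 half-lives, which leaves hardly any of the climb, so the last ratio is the plateau over L.

5. The denominator is poorer. Violet L reads 0.9% at 10.0 s, then 0.1% at 15.0 s, so this reckoning gives J alone for the early times. Amber L at 90.0 s and 120 s averages 2.65%. Holding L there is this reckoning's commitment, and it gives a last ratio of 9.89.

6. The forecast calls L “a slow, effectively irreversible leak” and gives 55, 35 and 5.7. Its last value differs from this reckoning's 9.89.

The flask gives 159, 35.7 and 11.1.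

    Q ⇌ J (K = 0.370, k = 0.0270 s⁻¹)
    J + G ⇌ L + G, rate k2*[G]*[J] forward; the back reaction follows from the equilibrium constant (K = 0.700, k = 1.00 M⁻¹ s⁻¹)
    2 G → Z (k = 16.0 M⁻¹ s⁻¹)

With the same half-life, J after 0.300 min reckons to 21.9%, and the flask holds 22.1%. The neighbouring flask takes 0.084 M of G, 4.00 times the charge. The step Q ⇌ J carries no G in the scheme, so the reckoning keeps 6.93 s and J of 2.01% at 0.80 s. The neighbour's ratio of 68.3 then means L of 0.0294%, against 0.0126% from 159 in the asked flask. At 3.0 min the neighbour holds J 26.3% and L 2.53%, against L 2.38% in the asked flask, and its ratio is 10.4.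

Readings and results come from a simulation with made-up constants; noise was put on by code.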